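The earlier runs and the new flask come from a simulation for substances that don't exist.

Ask first what is left over in the flask once substrate and other conformer have both reacted, if each takes one solid reagent: 0.150 mM.

| setting | oak | ash | flask |
|---|---|---|---|
| substrate | 0.50 mM | 0.50 mM | 0.50 mM |
| other conformer | 0.25 mM | 0.25 mM | 0.250 mM |
| solid reagent | 1.3 mM | 2 mM | 0.900 mM |
| remark | run made earlier | run made earlier |  |
| time |  |  | 2.0 min |

| run | time / min | target / % | isomer of the product A / % |
|---|---|---|---|
| oak | 0.200 | 7.6 | 0.5 |
| oak | 0.333 | 14.2 | 0.2 |
| oak | 0.500 | 20.2 | 1.5 |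
| oak | 0.833 | 29.7 | 1.8 |
| oak | 1.33 | 41.4 | 2.9 |
| oak | 2.50 | 55.6 | 4.1 |
| ash | 0.417 | 17.3 | 1.2 |
| ash | 0.833 | 31.2 | 2.3 |
| ash | 1.33 | 41.8 | 3.0 |
| ash | 1.50 | 44.9 | 3.4 |
| ash | 2.00 | 52.1 | 3.7 |
| ash | 2.50 | 54.5 | 4.0 |

(scatter of a reading: 0.5 percentage points)

- solid, in amounts per volume of the solution: solid reagent
- at the start none of the solid reagent is in solution

- ratio of target to isomer of the product A at 3.0 s
- ratio of target to isomer of the product A at 20 s
- ratio of target to isomer of the product A at 2.0 min
- which of target and isomer of the product A there is more of at 2.0 min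

Divide instead of subtracting, and this flask gets 1.20. Call this the cover: the turnovers of the pool, substrate and other conformer together, that the charge can pay for. With one solid reagent per turnover, a cover above one makes the pool the limiting reagent.

Now take the rate. Over its first 0.417 min, the ash run makes 0.444 min⁻¹ of the pool as target and isomer of the product A. From 1.50 min to 2.50 min it reads 0.102 min⁻¹. That is a slowing by 4.35, as read.

What slows it? More solid does not seem to matter: at 2.50 min, oak reads 55.6% target and ash 54.5%, with covers of 1.73 and 2.67. So I take the reaction as pseudo-first-order in the pool. By 2.00 min, ash reads 55.8% of the pool as these two products. That is a floor on what is spent, since I read nothing else. Counting these two alone, falling [substrate] gives a factor of 2.26. That count leaves a factor of 1.92 open, so the pool may be going somewhere these readings do not show.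

A slowing shared by both products leaves their ratio alone. So I expect the ash reading at 2.0 min, 14.1, with target ahead.

The forecast gives 14, 14 and 14, with target ahead: “Target/isomer is flat within noise”.

The flask gives 11.7 at 3.0 s, 14.0 at 20 s and 13.3 at 2.0 min, with 51.1% target against 3.85% isomer of the product A. The earliest ratio is lower than the middle one.

    substrate ⇌ other conformer (K = 0.210, k = 0.0490 s⁻¹)
    substrate + partner → target (k = 65.0 M⁻¹ s⁻¹)
    partner + other conformer → isomer of the product A (k = 14.0 M⁻¹ s⁻¹)
    solid reagent ⇌ partner, rate k4*(cs4 - [partner]) while solid is left; crystals form when [partner] > cs4 (solubility = 0.310 mM, k = 0.170 s⁻¹)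
    target ⇌ isomer of the product B (K = 0.560, k = 0.0870 s⁻¹)

At 20.0 min this flask holds 0% substrate and 0% other conformer, and [partner] stands at 0.150 mM, against the leftover of 0.150 mM. Now take the neighbouring flask with 2.0 mM of substrate. Its cover drops to 0.400, below one. At 2.00 min, target and both isomers of the products together stand at 40.0% of the pool, against a cover of 40.0%. Solid reagent there is down to 0%, and [partner] to 3.65 × 10⁻⁴ mM.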